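## Structural features

CNP0206369.0 is an achiral, linear octamer of oxygenated benzene rings (rings A to H) joined by seven diaryl ether oxygens and carrying twenty-one free phenolic hydroxyls; it has no stereocentre, so the whole problem is one of regiochemistry. Ring A is a 2,4,6-trihydroxyphenyl group bound through the oxygen on C1, between two hydroxyls. Rings B, D and F are 3,5-dihydroxy-1,4-phenylenedioxy units whose C1 oxygen (between two CH groups) points towards ring A and whose C4 oxygen (between two hydroxyls) points towards ring H; rings C, E and G are pentaoxygenated, with the two ether oxygens ortho to each other on C1 and C6 and hydroxyls on C3, C4 and C5; ring H is a 3,4,5-trihydroxyphenyl cap. Each ether oxygen therefore sits on at least one carbon flanked by two oxygens, which makes direct aryl–oxygen coupling at those carbons unattractive. The fragile element is the free polyphenol itself: its pyrogallol-type arrays oxidise readily in air, above all as phenoxides, and the ethers on C1 of rings B, D and F are phloroglucinol-type ethers that can exchange in hot acidic alcohol. The real difficulty is to form seven hindered ethers in a fixed order while twenty-one oxygens stay distinguishable, and then to release and isolate the polyphenol. The key step exploits ring B: its ether carbon C1 lies between the CH groups C2 and C6 and is meta to the oxygens on C3 and C5, with the C4 oxygen between them. This is the pattern formed when an aryloxyacetylene supplies C1 and C2 and a 3,4-dioxygenated cyclobutenone supplies C3 to C6, so the hindered A–O bond can come from a phenol and a chloroalkene and not from an aryl coupling.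

## Logic of the disconnections

35 ⇒ 34. The twenty O–CH3 bonds are cut. Free polyphenols would not survive the basic substitutions and peracid oxidations of the chain growth, and methyl is the smallest cap that is stable to both and is already present in purchasable building blocks. The gain is that all earlier chemistry runs on stable ethers that can be chromatographed. The demand is one exhaustive Lewis-acid demethylation that spares seven diaryl ethers, with a work-up that keeps air and hot acid away from the product.

34 ⇒ 31 + 19 (through 32 and 33); the same cut gives 28 ⇒ 25 + 19 and 22 ⇒ 18 + 19. The bond cut is the ether O–C1 bond of the incoming 3,5-dimethoxy ring (H, F or D), and the C4 oxygen of that ring is traced back to a formyl carbon. C1 is unhindered and para to C4, so a C4 aldehyde activates fluoride displacement and is then turned into the C4 hydroxyl by aryl migration to oxygen. The gain is one ring per two operations from a single fluoride, each cycle ending in a hindered phenol ready for the next. The demand is that a 2,6-disubstituted aryloxide attacks an aldehyde whose acceptor strength is lowered by two ortho methoxy groups, and that the peracid oxidises only the aldehyde.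

31 ⇒ 28 + 15 (through 29 and 30); the same cut gives 25 ⇒ 22 + 15 and 18 ⇒ 13 + 15. The bond cut is the ether O–C1 bond of the incoming pentaoxygenated ring (G, E or C), and its ortho C6 oxygen is traced back to a formyl carbon. The ortho relation of the two ether oxygens is used: a formyl group on C6 activates the C1 fluoride and afterwards becomes the C6 hydroxyl, the nucleophile of the next cycle. The gain is that one two-step cycle serves both ring types, so rings C to H need twelve steps and two building blocks. The demand is high, because the fluorine is para to a methoxy group and the nucleophile is flanked by two methoxy groups.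

15 ⇒ 14. The aryl–CHO bond is cut. The only two free positions of 14 are equivalent and activated by methoxy groups ortho and para, so electrophilic formylation can give one product only. The forward step must avoid chelation-assisted loss of the methoxy group next to the new aldehyde.

13 ⇒ 12 ⇒ 11. The O–CH2OCH3 bond on the central ring B oxygen and one flanking O–CH3 bond are cut. In 11 the three adjacent ring B oxygens are all different (free hydroxyl, acetal, methyl), so the central one can be freed alone. The group on the central oxygen must not move to the neighbouring phenoxide during methylation and must come off without touching methyl ethers, which is why an acetal and not a silyl ether is placed there.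

11 ⇒ 5 + 10. Two ring B bonds are cut, C1–C6 and C2–C3, so that C1 and C2 come from the alkyne of 5 and C3 to C6 from the four ring carbons of 10. This removes the A–O–B ether from the list of aryl couplings and delivers the three adjacent ring B oxygens differentiated. The gain is a ring and two carbon–carbon bonds in one thermal operation from two small fragments. The demand is that the ketene–alkyne union is regioselective and that 5 survives the temperature at which 10 opens.

5 ⇒ 3 ⇒ 1 + 2. The O–C(sp) bond is cut; both alkyne carbons come from 2. The hindered oxygen of 1 acts as a nucleophile towards a small electrophile, which is easy where aryl coupling would be hard. The forward steps need strong base at low temperature without lithiation of the electron-rich ring, and 5 must be used soon after it is made.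

10 ⇒ 9 ⇒ 8 ⇒ 6. The O–CH2OCH3 bond, then the C4–H bond (hydride), then one C–H bond with restoration of a methoxy group are cut, which leads back to 6 with its four ring carbons and four oxygens in place. The gain is a three-step access to the oxygenated four-carbon unit. The demand is that the second hydride attacks the ketone-like carbonyl of 8 and not the vinylogous ester carbonyl, and that labile 9 is protected at once.

## Other disconnections considered

Alternative 1: The cut is the ring D carbon–carbon bond between C4 (bearing the ether to ring E) and a hydroxyl-bearing neighbour, with both ring D ethers traced back to a 2-pyrone. In the forward step methoxide (Mg(OMe)2, then NaOMe) would open pyrone A1 to the ring-opened (2E)-3-aryloxy-5-oxohex-2-enoate A2, in which the ester and the ketone-bearing chain are cis as the pyrone dictates. The aryloxymethyl carbanion of A2 would then close onto the ester to give A3, the octamer with the ring D hydroxyls free. In its favour, it joins trimer phenol 18 and the E–H tetramer phenol A4 on a six-carbon linchpin, and both ring D ethers are made without hindered aryl coupling (addition–elimination at C4 of a pyrone, alkylation at a CH2). On convergence and longest linear sequence it is the better plan. Against it, A4 carries its free hydroxyl at the end from which the fluoride/Dakin cycle cannot grow a chain, so a second oligomer synthesis with other chemistry is needed. Methoxide may also displace the aryloxide from C4 of A1 instead of opening the lactone. The carbanion that must cyclise is less acidic than the methylene between the two carbonyl groups, so relactonisation competes, and all of this risk falls on two advanced fragments. Mechanistically it is an ionic polyketide-type aromatisation, while the chosen plan uses a pericyclic cascade on small molecules. In total step count it is expected to be equal or worse, and it leaves the A–B ether still to be made.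

Alternative 2: The cut is the ring C carbon–carbon bond between the hydroxyl carbon C6 and the aryloxy carbon C1. In the forward step, heating cyclobutenone A5 would open it to a dienylketene that closes by 6π electrocyclisation to trimer phenol A6, which is identical with 18. In its favour, all five ring C oxygens come from the squarate, the regiochemistry is fixed by connectivity, and the B–O–C ether would arise from O-vinylation of 13 and not from substitution on a deactivated fluoroarene; on that bond it is the better plan. It also spends its ring synthesis on the ring that is hardest to buy, a better structural fit than building ring B. In mechanism it is the equal of the chosen key step (cyclobutenone, ketene, 6π closure). Against it, A5 would need a β-aryloxyvinyl anion, which can expel aryloxide, and O-methylation of a hindered tertiary cyclobutenol. It would take about four steps per ring against two for the fluoride/Dakin cycle, repeated for rings C, E and G. It also starts from 13 and so does not replace the chosen key step but follows it.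

Alternative 3: The cut is the ring A carbon–carbon bond between the ether-bearing carbon and a hydroxyl-bearing neighbour. In the forward step NaOMe in methanol would deprotonate the aryloxymethyl carbon of triketide A7, which closes onto the ester (C6 to C1) and enolises to A8, the octamer with the ring A triol free. In its favour, the hindered A–O bond is made by alkylation of a phenol, which equals the chosen plan in avoiding aryl coupling at that carbon. Ring A needs no protecting groups (three fewer ethers to cleave, a point on which it is better), and for ring A alone it takes fewer steps than the eight needed to reach 13. Against it, A7 requires the B–H heptamer phenol A9 with its free hydroxyl on C1 of ring B, so the chain would have to grow from ring H towards ring B, the direction in which the fluoride/Dakin cycle cannot run. A 3,5-dioxo ester also tends to lactonise to a 4-hydroxy-2-pyrone in preference to C-acylation from its least acidic carbon. The air-sensitive free phloroglucinol would be formed in methoxide at the very end on the most valuable intermediate. The chosen plan forms the same ether first, on simple material, where a failure costs little.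

Key step: step 6

Assumption: 5-fluoro-1,2,3-trimethoxybenzene (14) and 4-fluoro-2,6-dimethoxybenzaldehyde (19) are taken as purchasable building blocks; 14 is otherwise one Balz–Schiemann fluorination away from 3,4,5-trimethoxyaniline.

## Route

Step 1
Reactants: 1 2,4,6-trimethoxyphenol; 2 trichloroethylene
Product: 3 2-{[(E)-1,2-dichloroethenyl]oxy}-1,3,5-trimethoxybenzene
Conditions: K2CO3, DMF, 70 °C
Reagents that add atoms: none
Why: Base turns trichloroethylene into dichloroacetylene in situ and the phenoxide adds to it in anti fashion (vinylic substitution by elimination–addition), which should give the (E)-dichlorovinyl ether; the bond forms at oxygen with a small electrophile, so the two ortho methoxy groups of ring A do not interfere.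

Step 2
Reactants: 3 2-{[(E)-1,2-dichloroethenyl]oxy}-1,3,5-trimethoxybenzene
Product: 5 2-(ethynyloxy)-1,3,5-trimethoxybenzene, via lithium (2,4,6-trimethoxyphenoxy)acetylide 4 (not isolated)
Conditions: n-BuLi (2.1 equiv), Et2O, −78 → −40 °C; then H2O, −78 °C
Reagents that add atoms: none
Why: Deprotonation, β-elimination of LiCl to the chloroalkyne and chlorine–lithium exchange (the dichlorovinyl ether route to ynol ethers) should give acetylide 4, which is protonated cold; low temperature avoids lithiation between the methoxy groups, and 5 is filtered through basic alumina and used at once.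

Step 3
Reactants: 6 dimethyl squarate
Product: 8 3-methoxycyclobut-3-ene-1,2-dione, via 4-hydroxy-2,3-dimethoxycyclobut-2-en-1-one 7 (not isolated)
Conditions: LiAlH(OtBu)3 (1.05 equiv), THF, −78 °C; then 6 M HCl, CH2Cl2, rt
Reagents that add atoms: none
Why: The hindered hydride adds once to a squarate carbonyl; acid then ionises the allylic hydroxyl of 7, the cation is stabilised as an oxocarbenium ion at the methoxy-bearing terminus, and loss of methanol gives the semisquarate (the known acid-induced carbonyl transposition of squarate adducts).

Step 4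
Reactants: 8 3-methoxycyclobut-3-ene-1,2-dione
Product: 9 (±)-4-hydroxy-3-methoxycyclobut-2-en-1-one
Conditions: LiAlH(OtBu)3 (1.0 equiv), THF, −78 °C; aq. potassium sodium tartrate, 0 °C
Reagents that add atoms: none
Why: The carbonyl next to the methoxy-bearing carbon is ketone-like and the other is a vinylogous ester, so 1,2-addition of the mild hydride should occur at the former, as carbon nucleophiles do with alkoxycyclobutenediones; the new stereocentre forms racemic and is lost in step 6, and 9 is taken on crude because it is labile to acid and base.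

Step 5
Reactants: 9 (±)-4-hydroxy-3-methoxycyclobut-2-en-1-one
Product: 10 (±)-3-methoxy-4-(methoxymethoxy)cyclobut-2-en-1-one
Conditions: MOMCl, iPr2NEt, CH2Cl2, 0 °C → rt
Reagents that add atoms: chloromethyl methyl ether, COCCl
Why: O-alkylation of a secondary alcohol with a reactive chloromethyl ether under a hindered amine is mild enough for the hydroxycyclobutenone; an acetal is chosen over a silyl ether because it cannot shift to the neighbouring phenoxide oxygen in step 7 and tolerates a basic work-up after step 6.

Step 6
Reactants: 5 2-(ethynyloxy)-1,3,5-trimethoxybenzene; 10 (±)-3-methoxy-4-(methoxymethoxy)cyclobut-2-en-1-one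
Product: 11 3-methoxy-2-(methoxymethoxy)-5-(2,4,6-trimethoxyphenoxy)phenol
Conditions: PhMe, 80 → 110 °C, slow addition of 10 to 5 (1.3 equiv), Ar
Reagents that add atoms: none
Why: Heating opens 10 by 4π electrocyclic ring opening to a vinylketene, the acetal oxygen rotating outwards. The ynol ether then adds across the ketene C=C in a polar [2+2] step: its CH terminus attacks the ketene carbonyl carbon and its oxygen-bearing carbon bonds to the ketene α-carbon, giving a 3-aryloxy-4-vinylcyclobutenone. This opens again (4π) to a dienylketene, which closes ring B by thermal 6π electrocyclisation between the ketene carbon and the acetal-bearing terminus and tautomerises to the phenol. The closest known reaction type is the Danheiser benzannulation of cyclobutenones with alkoxy- or siloxyacetylenes, which gives resorcinol derivatives with this orientation. No stereocentre is created, since the racemic sp3 carbon of 10 becomes aromatic. The selectivity needed is regiochemical: the aryloxy carbon must end up meta to the new hydroxyl and between two CH groups, and this is secured by the polarisation of the ynol ether (nucleophilic CH terminus, cation-stabilising oxygen-bearing carbon) matched to the electrophilic ketene carbon. Ketene dimerisation and acylation of the product phenol are held back by slow addition and excess 5, and any aryl ester formed can be cleaved with K2CO3 in MeOH, which the acetal tolerates.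

Step 7
Reactants: 11 3-methoxy-2-(methoxymethoxy)-5-(2,4,6-trimethoxyphenoxy)phenol
Product: 12 1,3-dimethoxy-2-(methoxymethoxy)-5-(2,4,6-trimethoxyphenoxy)benzene
Conditions: MeI, K2CO3, acetone, 50 °C
Reagents that add atoms: iodomethane, CI
Why: Williamson methylation of the only free phenol; the neighbouring acetal cannot transfer to the phenoxide, so the three ring B oxygens stay differentiated.

Step 8
Reactants: 12 1,3-dimethoxy-2-(methoxymethoxy)-5-(2,4,6-trimethoxyphenoxy)benzene
Product: 13 2,6-dimethoxy-4-(2,4,6-trimethoxyphenoxy)phenol
Conditions: HCl (cat.), MeOH, 45 °C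
Reagents that add atoms: none
Why: Acid-catalysed acetal exchange with methanol removes the methoxymethyl group under conditions that leave aryl methyl ethers and the fully alkylated diaryl ether untouched, freeing the hindered ring B hydroxyl.

Step 9
Reactants: 14 5-fluoro-1,2,3-trimethoxybenzene
Product: 15 6-fluoro-2,3,4-trimethoxybenzaldehyde
Conditions: Cl2CHOMe, TiCl4, CH2Cl2, −10 → 0 °C; then ice water
Reagents that add atoms: dichloromethyl methyl ether, COC(Cl)Cl; water, O
Why: Rieche formylation of a trimethoxybenzene; the two free positions are equivalent, each ortho and para to methoxy groups, so only one aldehyde can form, and the low temperature guards against demethylation next to the new carbonyl.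

Step 10
Reactants: 13 2,6-dimethoxy-4-(2,4,6-trimethoxyphenoxy)phenol; 15 6-fluoro-2,3,4-trimethoxybenzaldehyde
Product: 16 6-[2,6-dimethoxy-4-(2,4,6-trimethoxyphenoxy)phenoxy]-2,3,4-trimethoxybenzaldehyde
Conditions: Cs2CO3, DMSO (degassed), 110 °C, Ar
Reagents that add atoms: none
Why: Nucleophilic aromatic substitution of a fluoride ortho to a formyl group by a phenoxide (addition–elimination through a Meisenheimer complex stabilised by the aldehyde), a standard diaryl ether synthesis; the caesium phenoxide in DMSO is used because the nucleophile is 2,6-disubstituted and the methoxy group para to fluorine lowers the electrophilicity.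

Step 11
Reactants: 16 6-[2,6-dimethoxy-4-(2,4,6-trimethoxyphenoxy)phenoxy]-2,3,4-trimethoxybenzaldehyde
Product: 18 6-[2,6-dimethoxy-4-(2,4,6-trimethoxyphenoxy)phenoxy]-2,3,4-trimethoxyphenol, via aryl formate 17 (not isolated)
Conditions: mCPBA (1.1 equiv), CH2Cl2, 0 °C → rt; then MeOH, HCl (cat.), rt
Reagents that add atoms: 3-chloroperbenzoic acid, OOC(=O)c1cccc(Cl)c1
Why: Dakin-type Baeyer–Villiger oxidation: the electron-rich aryl group migrates in preference to hydrogen to give formate 17, which methanol cleaves to the ring C phenol; a small excess of peracid at low temperature should spare the other electron-rich rings.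

Step 12
Reactants: 18 6-[2,6-dimethoxy-4-(2,4,6-trimethoxyphenoxy)phenoxy]-2,3,4-trimethoxyphenol; 19 4-fluoro-2,6-dimethoxybenzaldehyde
Product: 20 A–D tetramer aldehyde (18 carrying a 4-formyl-3,5-dimethoxyphenyl ring D on its ring C hydroxyl oxygen)
Conditions: Cs2CO3, DMSO (degassed), 100 °C, Ar
Reagents that add atoms: none
Why: Nucleophilic aromatic substitution of a fluoride para to a formyl group; the attacked carbon lies between two CH groups, so the hindered ring C phenoxide meets little steric resistance, and the methoxy groups meta to fluorine do not deactivate the site.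

Step 13
Reactants: 20 A–D tetramer aldehyde
Product: 22 A–D tetramer phenol (18 carrying a 4-hydroxy-3,5-dimethoxyphenyl ring D on its ring C oxygen), via aryl formate 21 (not isolated)
Conditions: mCPBA (1.1 equiv), CH2Cl2, 0 °C → rt; then MeOH, HCl (cat.), rt
Reagents that add atoms: 3-chloroperbenzoic acid, OOC(=O)c1cccc(Cl)c1
Why: Dakin-type Baeyer–Villiger oxidation of a 2,6-dimethoxy-4-aryloxybenzaldehyde, whose aryl group is strongly favoured to migrate; methanolysis of the formate frees the hindered ring D hydroxyl.

Step 14
Reactants: 22 A–D tetramer phenol; 15 6-fluoro-2,3,4-trimethoxybenzaldehyde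
Product: 23 A–E pentamer aldehyde (22 carrying a 2-formyl-3,4,5-trimethoxyphenyl ring E on its ring D hydroxyl oxygen)
Conditions: Cs2CO3, DMSO (degassed), 110 °C, Ar
Reagents that add atoms: none
Why: The same ortho-formyl-activated nucleophilic aromatic substitution as in step 10; the ring D phenoxide has the same 2,6-dimethoxy environment as the ring B phenoxide, so the same reactivity is expected.

Step 15
Reactants: 23 A–E pentamer aldehyde
Product: 25 A–E pentamer phenol (22 carrying a 2-hydroxy-3,4,5-trimethoxyphenyl ring E on its ring D oxygen), via aryl formate 24 (not isolated)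
Conditions: mCPBA (1.1 equiv), CH2Cl2, 0 °C → rt; then MeOH, HCl (cat.), rt
Reagents that add atoms: 3-chloroperbenzoic acid, OOC(=O)c1cccc(Cl)c1
Why: Dakin-type Baeyer–Villiger oxidation of the electron-rich ring E aldehyde followed by methanolysis of the formate, as in step 11.

Step 16
Reactants: 25 A–E pentamer phenol; 19 4-fluoro-2,6-dimethoxybenzaldehyde
Product: 26 A–F hexamer aldehyde (25 carrying a 4-formyl-3,5-dimethoxyphenyl ring F on its ring E hydroxyl oxygen)
Conditions: Cs2CO3, DMSO (degassed), 100 °C, Ar
Reagents that add atoms: none
Why: Para-formyl-activated nucleophilic aromatic substitution at an unhindered C–F carbon, as in step 12.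

Step 17
Reactants: 26 A–F hexamer aldehyde
Product: 28 A–F hexamer phenol (25 carrying a 4-hydroxy-3,5-dimethoxyphenyl ring F on its ring E oxygen), via aryl formate 27 (not isolated)
Conditions: mCPBA (1.1 equiv), CH2Cl2, 0 °C → rt; then MeOH, HCl (cat.), rt
Reagents that add atoms: 3-chloroperbenzoic acid, OOC(=O)c1cccc(Cl)c1
Why: Dakin-type Baeyer–Villiger oxidation with aryl migration and methanolysis of the formate, as in step 13.

Step 18
Reactants: 28 A–F hexamer phenol; 15 6-fluoro-2,3,4-trimethoxybenzaldehyde
Product: 29 A–G heptamer aldehyde (28 carrying a 2-formyl-3,4,5-trimethoxyphenyl ring G on its ring F hydroxyl oxygen)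
Conditions: Cs2CO3, DMSO (degassed), 110 °C, Ar
Reagents that add atoms: none
Why: Ortho-formyl-activated nucleophilic aromatic substitution by a 2,6-dimethoxyphenoxide, as in steps 10 and 14.

Step 19
Reactants: 29 A–G heptamer aldehyde
Product: 31 A–G heptamer phenol (28 carrying a 2-hydroxy-3,4,5-trimethoxyphenyl ring G on its ring F oxygen), via aryl formate 30 (not isolated)
Conditions: mCPBA (1.1 equiv), CH2Cl2, 0 °C → rt; then MeOH, HCl (cat.), rt
Reagents that add atoms: 3-chloroperbenzoic acid, OOC(=O)c1cccc(Cl)c1
Why: Dakin-type Baeyer–Villiger oxidation of the ring G aldehyde and methanolysis of the formate, as in steps 11 and 15.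

Step 20
Reactants: 31 A–G heptamer phenol; 19 4-fluoro-2,6-dimethoxybenzaldehyde
Product: 32 A–H octamer aldehyde (31 carrying a 4-formyl-3,5-dimethoxyphenyl ring H on its ring G hydroxyl oxygen)
Conditions: Cs2CO3, DMSO (degassed), 100 °C, Ar
Reagents that add atoms: none
Why: Para-formyl-activated nucleophilic aromatic substitution, by now used twice on the same phenol type; the formyl group is kept because it becomes the C4 oxygen of ring H.

Step 21
Reactants: 32 A–H octamer aldehyde
Product: 34 A–H octamer phenol (twenty methyl ethers; ring H C4 hydroxyl free), via aryl formate 33 (not isolated)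
Conditions: mCPBA (1.1 equiv), CH2Cl2, 0 °C → rt; then MeOH, HCl (cat.), rt
Reagents that add atoms: 3-chloroperbenzoic acid, OOC(=O)c1cccc(Cl)c1
Why: Dakin-type Baeyer–Villiger oxidation installs the last of the twenty-one oxygens; the free hydroxyl needs no capping because the next step frees all the others.

Step 22
Reactants: 34 A–H octamer phenol
Product: 35 CNP0206369.0
Conditions: BBr3 (40 equiv), CH2Cl2, −78 °C → rt; then H2O, 0 °C; Ar, degassed solvents
Reagents that add atoms: none
Why: Lewis-acid cleavage of aryl methyl ethers (bromide attacks the methyl group of the boron-bound ether), a reaction that does not break diaryl ethers; a cold aqueous quench, rapid removal of acid and exclusion of air guard the pyrogallol units and the phloroglucinol-type ethers of rings B, D and F.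

## Compound list

1 | 2,4,6-trimethoxyphenol | COc1cc(OC)c(O)c(OC)c1 | starting material
2 | trichloroethylene | ClC=C(Cl)Cl | starting material
3 | 2-{[(E)-1,2-dichloroethenyl]oxy}-1,3,5-trimethoxybenzene | Cl/C=C(/Cl)Oc1c(OC)cc(OC)cc1OC | intermediate
4 | lithium (2,4,6-trimethoxyphenoxy)acetylide | [Li]C#COc1c(OC)cc(OC)cc1OC | intermediate (not isolated)
5 | 2-(ethynyloxy)-1,3,5-trimethoxybenzene | C#COc1c(OC)cc(OC)cc1OC | intermediate
6 | dimethyl squarate (3,4-dimethoxycyclobut-3-ene-1,2-dione) | COC1=C(OC)C(=O)C1=O | starting material
7 | (±)-4-hydroxy-2,3-dimethoxycyclobut-2-en-1-one | COC1=C(OC)C(O)C1=O | intermediate (not isolated)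
8 | 3-methoxycyclobut-3-ene-1,2-dione | COC1=CC(=O)C1=O | intermediate
9 | (±)-4-hydroxy-3-methoxycyclobut-2-en-1-one | COC1=CC(=O)C1O | intermediate
10 | (±)-3-methoxy-4-(methoxymethoxy)cyclobut-2-en-1-one | COCOC1C(=O)C=C1OC | intermediate
11 | 3-methoxy-2-(methoxymethoxy)-5-(2,4,6-trimethoxyphenoxy)phenol | COCOc1c(O)cc(Oc2c(OC)cc(OC)cc2OC)cc1OC | intermediate
12 | 1,3-dimethoxy-2-(methoxymethoxy)-5-(2,4,6-trimethoxyphenoxy)benzene | COCOc1c(OC)cc(Oc2c(OC)cc(OC)cc2OC)cc1OC | intermediate
13 | 2,6-dimethoxy-4-(2,4,6-trimethoxyphenoxy)phenol | COc1cc(OC)c(c(OC)c1)Oc1cc(OC)c(O)c(OC)c1 | intermediate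
14 | 5-fluoro-1,2,3-trimethoxybenzene | COc1cc(F)cc(OC)c1OC | starting material
15 | 6-fluoro-2,3,4-trimethoxybenzaldehyde | COc1cc(F)c(C=O)c(OC)c1OC | intermediate
16 | 6-[2,6-dimethoxy-4-(2,4,6-trimethoxyphenoxy)phenoxy]-2,3,4-trimethoxybenzaldehyde (A–C trimer aldehyde) | COc1cc(OC)c(c(OC)c1)Oc1cc(OC)c(c(OC)c1)Oc1cc(OC)c(OC)c(OC)c1C=O | intermediate
17 | 6-[2,6-dimethoxy-4-(2,4,6-trimethoxyphenoxy)phenoxy]-2,3,4-trimethoxyphenyl formate | COc1cc(OC)c(c(OC)c1)Oc1cc(OC)c(c(OC)c1)Oc1cc(OC)c(OC)c(OC)c1OC=O | intermediate (not isolated)
18 | 6-[2,6-dimethoxy-4-(2,4,6-trimethoxyphenoxy)phenoxy]-2,3,4-trimethoxyphenol (A–C trimer phenol) | COc1cc(OC)c(c(OC)c1)Oc1cc(OC)c(c(OC)c1)Oc1cc(OC)c(OC)c(OC)c1O | intermediate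
19 | 4-fluoro-2,6-dimethoxybenzaldehyde | COc1cc(F)cc(OC)c1C=O | starting material
20 | A–D tetramer aldehyde (18 with a 4-formyl-3,5-dimethoxyphenyl group on the ring C oxygen) | COc1cc(OC)c(c(OC)c1)Oc1cc(OC)c(c(OC)c1)Oc1cc(OC)c(OC)c(OC)c1Oc1cc(OC)c(C=O)c(OC)c1 | intermediate
21 | A–D tetramer formate (20 with formyloxy in place of formyl) | COc1cc(OC)c(c(OC)c1)Oc1cc(OC)c(c(OC)c1)Oc1cc(OC)c(OC)c(OC)c1Oc1cc(OC)c(OC=O)c(OC)c1 | intermediate (not isolated)
22 | A–D tetramer phenol (18 with a 4-hydroxy-3,5-dimethoxyphenyl group on the ring C oxygen) | COc1cc(OC)c(c(OC)c1)Oc1cc(OC)c(c(OC)c1)Oc1cc(OC)c(OC)c(OC)c1Oc1cc(OC)c(O)c(OC)c1 | intermediate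
23 | A–E pentamer aldehyde (22 with a 2-formyl-3,4,5-trimethoxyphenyl group on the ring D oxygen) | COc1cc(OC)c(c(OC)c1)Oc1cc(OC)c(c(OC)c1)Oc1cc(OC)c(OC)c(OC)c1Oc1cc(OC)c(c(OC)c1)Oc1cc(OC)c(OC)c(OC)c1C=O | intermediate
24 | A–E pentamer formate (23 with formyloxy in place of formyl) | COc1cc(OC)c(c(OC)c1)Oc1cc(OC)c(c(OC)c1)Oc1cc(OC)c(OC)c(OC)c1Oc1cc(OC)c(c(OC)c1)Oc1cc(OC)c(OC)c(OC)c1OC=O | intermediate (not isolated)
25 | A–E pentamer phenol (22 with a 2-hydroxy-3,4,5-trimethoxyphenyl group on the ring D oxygen) | COc1cc(OC)c(c(OC)c1)Oc1cc(OC)c(c(OC)c1)Oc1cc(OC)c(OC)c(OC)c1Oc1cc(OC)c(c(OC)c1)Oc1cc(OC)c(OC)c(OC)c1O | intermediate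
26 | A–F hexamer aldehyde (25 with a 4-formyl-3,5-dimethoxyphenyl group on the ring E oxygen) | COc1cc(OC)c(c(OC)c1)Oc1cc(OC)c(c(OC)c1)Oc1cc(OC)c(OC)c(OC)c1Oc1cc(OC)c(c(OC)c1)Oc1cc(OC)c(OC)c(OC)c1Oc1cc(OC)c(C=O)c(OC)c1 | intermediate
27 | A–F hexamer formate (26 with formyloxy in place of formyl) | COc1cc(OC)c(c(OC)c1)Oc1cc(OC)c(c(OC)c1)Oc1cc(OC)c(OC)c(OC)c1Oc1cc(OC)c(c(OC)c1)Oc1cc(OC)c(OC)c(OC)c1Oc1cc(OC)c(OC=O)c(OC)c1 | intermediate (not isolated)
28 | A–F hexamer phenol (25 with a 4-hydroxy-3,5-dimethoxyphenyl group on the ring E oxygen) | COc1cc(OC)c(c(OC)c1)Oc1cc(OC)c(c(OC)c1)Oc1cc(OC)c(OC)c(OC)c1Oc1cc(OC)c(c(OC)c1)Oc1cc(OC)c(OC)c(OC)c1Oc1cc(OC)c(O)c(OC)c1 | intermediate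
29 | A–G heptamer aldehyde (28 with a 2-formyl-3,4,5-trimethoxyphenyl group on the ring F oxygen) | COc1cc(OC)c(c(OC)c1)Oc1cc(OC)c(c(OC)c1)Oc1cc(OC)c(OC)c(OC)c1Oc1cc(OC)c(c(OC)c1)Oc1cc(OC)c(OC)c(OC)c1Oc1cc(OC)c(c(OC)c1)Oc1cc(OC)c(OC)c(OC)c1C=O | intermediate
30 | A–G heptamer formate (29 with formyloxy in place of formyl) | COc1cc(OC)c(c(OC)c1)Oc1cc(OC)c(c(OC)c1)Oc1cc(OC)c(OC)c(OC)c1Oc1cc(OC)c(c(OC)c1)Oc1cc(OC)c(OC)c(OC)c1Oc1cc(OC)c(c(OC)c1)Oc1cc(OC)c(OC)c(OC)c1OC=O | intermediate (not isolated)
31 | A–G heptamer phenol (28 with a 2-hydroxy-3,4,5-trimethoxyphenyl group on the ring F oxygen) | COc1cc(OC)c(c(OC)c1)Oc1cc(OC)c(c(OC)c1)Oc1cc(OC)c(OC)c(OC)c1Oc1cc(OC)c(c(OC)c1)Oc1cc(OC)c(OC)c(OC)c1Oc1cc(OC)c(c(OC)c1)Oc1cc(OC)c(OC)c(OC)c1O | intermediate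
32 | A–H octamer aldehyde (31 with a 4-formyl-3,5-dimethoxyphenyl group on the ring G oxygen) | COc1cc(OC)c(c(OC)c1)Oc1cc(OC)c(c(OC)c1)Oc1cc(OC)c(OC)c(OC)c1Oc1cc(OC)c(c(OC)c1)Oc1cc(OC)c(OC)c(OC)c1Oc1cc(OC)c(c(OC)c1)Oc1cc(OC)c(OC)c(OC)c1Oc1cc(OC)c(C=O)c(OC)c1 | intermediate
33 | A–H octamer formate (32 with formyloxy in place of formyl) | COc1cc(OC)c(c(OC)c1)Oc1cc(OC)c(c(OC)c1)Oc1cc(OC)c(OC)c(OC)c1Oc1cc(OC)c(c(OC)c1)Oc1cc(OC)c(OC)c(OC)c1Oc1cc(OC)c(c(OC)c1)Oc1cc(OC)c(OC)c(OC)c1Oc1cc(OC)c(OC=O)c(OC)c1 | intermediate (not isolated)
34 | A–H octamer phenol (icosa-O-methyl ether of 35; ring H C4 hydroxyl free) | COc1cc(OC)c(c(OC)c1)Oc1cc(OC)c(c(OC)c1)Oc1cc(OC)c(OC)c(OC)c1Oc1cc(OC)c(c(OC)c1)Oc1cc(OC)c(OC)c(OC)c1Oc1cc(OC)c(c(OC)c1)Oc1cc(OC)c(OC)c(OC)c1Oc1cc(OC)c(O)c(OC)c1 | intermediate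
35 | CNP0206369.0 | Oc1cc(O)c(Oc2cc(O)c(Oc3cc(O)c(O)c(O)c3Oc3cc(O)c(Oc4cc(O)c(O)c(O)c4Oc4cc(O)c(Oc5cc(O)c(O)c(O)c5Oc5cc(O)c(O)c(O)c5)c(O)c4)c(O)c3)c(O)c2)c(O)c1 | target

## Step count and least certain steps

Total step count: 22. Longest linear sequence: 19 steps, from 6 to 35 (steps 3 to 8 and 10 to 22); the branch from 1 joins at step 6 after two steps and the building block 15 takes one step.

Step 6 (key step). The most likely failure is decomposition of the terminal aryl ynol ether (oligomerisation or hydration) before the donor-substituted cyclobutenone has opened, together with dimerisation of the vinylketene or its capture by the product phenol. The two components are needed at the same temperature but differ in thermal stability. Fallback: the A–B phenol is reached by the substitution/oxidation cycle used later in the route. The fallback sets out from 1, which is heated with 19 (Cs2CO3, DMSO, 100 °C) to give 2,6-dimethoxy-4-(2,4,6-trimethoxyphenoxy)benzaldehyde F1. Oxidation with mCPBA gives 2,6-dimethoxy-4-(2,4,6-trimethoxyphenoxy)phenyl formate F2, and methanolysis returns the route at 13.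

Step 4. The most likely failure is over-reduction or hydride delivery to the wrong carbonyl or to the enone terminus, followed by ring cleavage of the hydroxycyclobutenone during work-up. The two carbonyl groups differ only by conjugation and the product is an acid- and base-labile α-ketol. Fallback: the oxygenated cyclobutenone is built by ketene–ynol ether [2+2] cycloaddition instead of by reduction. Methoxyethyne F3 is prepared from purchased chloroacetaldehyde dimethyl acetal (NaNH2, liquid NH3). It is combined with (benzyloxy)ketene F4, generated from purchased benzyloxyacetyl chloride and Et3N, to give (±)-4-(benzyloxy)-3-methoxycyclobut-2-en-1-one F5. The fallback sets out from 5, which is heated with F5 as in step 6 to give 2-(benzyloxy)-3-methoxy-5-(2,4,6-trimethoxyphenoxy)phenol F6. Methylation (MeI, K2CO3) gives 2-(benzyloxy)-1,3-dimethoxy-5-(2,4,6-trimethoxyphenoxy)benzene F7, and hydrogenolysis (H2, Pd/C, EtOAc) returns the route at 13.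

Step 2. The most likely failure is loss of the terminal ynol ether by polymerisation or acid-induced hydration during isolation, or ring lithiation if the mixture warms. Terminal aryloxyacetylenes are among the least stable ynol ethers. Fallback: the acetylide is kept as its C-silyl derivative. The fallback sets out from 3: acetylide 4, formed as in step 2, is quenched with Me3SiCl to give trimethyl[(2,4,6-trimethoxyphenoxy)ethynyl]silane F8, which can be purified and stored. The silyl group is removed (K2CO3, MeOH, 0 °C) just before step 6, which returns the route at 5.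

Step 10 (and its repeats, steps 14 and 18). The most likely failure is sluggish fluoride displacement, with demethylation of the aldehyde by the phenoxide or slow oxidation of the phenoxide taking over at the temperature required. The fluorine is para to a donor methoxy group and the nucleophile is 2,6-disubstituted. Fallback: copper-catalysed aryl ether coupling replaces the uncatalysed substitution. 6-Bromo-2,3,4-trimethoxybenzaldehyde F9 is made from purchased 5-bromo-1,2,3-trimethoxybenzene by the formylation of step 9. The fallback sets out from 13, which is coupled with F9 (CuI, picolinic acid, K3PO4, DMSO, 90 °C); this returns the route at 16, and the same change serves for 23 and 29.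

Step 22. The most likely failure is incomplete cleavage of the twenty ethers combined with air oxidation of the free polyphenol and acid-promoted exchange of the phloroglucinol-type ethers during work-up, which would leave an inseparable mixture. Fallback: the polyphenol is isolated as a derivative. The fallback sets out from 34: the crude product of the BBr3 treatment is acetylated (Ac2O, pyridine) to the henicosa-O-acetyl derivative of 35 F10, which is stable and can be purified on silica. Mild deacetylation (NH4OAc, aqueous MeOH, Ar) returns the route at 35.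

## Further compounds

F1 | step 6 | 2,6-dimethoxy-4-(2,4,6-trimethoxyphenoxy)benzaldehyde | COc1cc(OC)c(c(OC)c1)Oc1cc(OC)c(C=O)c(OC)c1
F2 | step 6 | 2,6-dimethoxy-4-(2,4,6-trimethoxyphenoxy)phenyl formate | COc1cc(OC)c(c(OC)c1)Oc1cc(OC)c(OC=O)c(OC)c1
F3 | step 4 | methoxyethyne | COC#C
F4 | step 4 | (benzyloxy)ketene | O=C=COCc1ccccc1
F5 | step 4 | (±)-4-(benzyloxy)-3-methoxycyclobut-2-en-1-one | COC1=CC(=O)C1OCc1ccccc1
F6 | step 4 | 2-(benzyloxy)-3-methoxy-5-(2,4,6-trimethoxyphenoxy)phenol | COc1cc(Oc2c(OC)cc(OC)cc2OC)cc(O)c1OCc1ccccc1
F7 | step 4 | 2-(benzyloxy)-1,3-dimethoxy-5-(2,4,6-trimethoxyphenoxy)benzene | COc1cc(Oc2c(OC)cc(OC)cc2OC)cc(OC)c1OCc1ccccc1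
F8 | step 2 | trimethyl[(2,4,6-trimethoxyphenoxy)ethynyl]silane | C[Si](C)(C)C#COc1c(OC)cc(OC)cc1OC
F9 | step 10 | 6-bromo-2,3,4-trimethoxybenzaldehyde | COc1cc(Br)c(C=O)c(OC)c1OC
F10 | step 22 | henicosa-O-acetyl derivative of 35 | CC(=O)Oc1cc(OC(C)=O)c(c(OC(C)=O)c1)Oc1cc(OC(C)=O)c(c(OC(C)=O)c1)Oc1cc(OC(C)=O)c(OC(C)=O)c(OC(C)=O)c1Oc1cc(OC(C)=O)c(c(OC(C)=O)c1)Oc1cc(OC(C)=O)c(OC(C)=O)c(OC(C)=O)c1Oc1cc(OC(C)=O)c(c(OC(C)=O)c1)Oc1cc(OC(C)=O)c(OC(C)=O)c(OC(C)=O)c1Oc1cc(OC(C)=O)c(OC(C)=O)c(OC(C)=O)c1
A1 | alternative 1 | 4-aryloxy-6-(aryloxymethyl)-2H-pyran-2-one carrying the A–C trimer on the C4 oxygen and the E–H tetramer on the CH2 oxygen | COc1cc(OC)c(c(OC)c1)Oc1cc(OC)c(c(OC)c1)Oc1cc(OC)c(OC)c(OC)c1OC1=CC(=O)OC(=C1)COc1cc(OC)c(OC)c(OC)c1Oc1cc(OC)c(c(OC)c1)Oc1cc(OC)c(OC)c(OC)c1Oc1cc(OC)c(OC)c(OC)c1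
A2 | alternative 1 | methyl (2E)-3-aryloxy-6-aryloxy-5-oxohex-2-enoate from methanolysis of A1 | COc1cc(OC)c(c(OC)c1)Oc1cc(OC)c(c(OC)c1)Oc1cc(OC)c(OC)c(OC)c1O/C(CC(=O)COc1cc(OC)c(OC)c(OC)c1Oc1cc(OC)c(c(OC)c1)Oc1cc(OC)c(OC)c(OC)c1Oc1cc(OC)c(OC)c(OC)c1)=C/C(=O)OC
A3 | alternative 1 | octamer with the ring D hydroxyls free and nineteen methyl ethers | COc1cc(OC)c(c(OC)c1)Oc1cc(OC)c(c(OC)c1)Oc1cc(OC)c(OC)c(OC)c1Oc1cc(O)c(c(O)c1)Oc1cc(OC)c(OC)c(OC)c1Oc1cc(OC)c(c(OC)c1)Oc1cc(OC)c(OC)c(OC)c1Oc1cc(OC)c(OC)c(OC)c1
A4 | alternative 1 | E–H tetramer phenol (rings E to H as methyl ethers; hydroxyl free on C1 of ring E) | Oc1cc(OC)c(OC)c(OC)c1Oc1cc(OC)c(c(OC)c1)Oc1cc(OC)c(OC)c(OC)c1Oc1cc(OC)c(OC)c(OC)c1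
A5 | alternative 2 | (±)-4-{(Z)-2-[2,6-dimethoxy-4-(2,4,6-trimethoxyphenoxy)phenoxy]ethenyl}-2,3,4-trimethoxycyclobut-2-en-1-one | COC1=C(OC)C(OC)(/C=C\Oc2c(OC)cc(Oc3c(OC)cc(OC)cc3OC)cc2OC)C1=O
A6 | alternative 2 | 6-[2,6-dimethoxy-4-(2,4,6-trimethoxyphenoxy)phenoxy]-2,3,4-trimethoxyphenol (identical with 18) | COc1cc(OC)c(c(OC)c1)Oc1cc(OC)c(c(OC)c1)Oc1cc(OC)c(OC)c(OC)c1O
A7 | alternative 3 | methyl 6-aryloxy-3,5-dioxohexanoate carrying the B–H heptamer on the C6 oxygen | COC(=O)CC(=O)CC(=O)COc1cc(OC)c(c(OC)c1)Oc1cc(OC)c(OC)c(OC)c1Oc1cc(OC)c(c(OC)c1)Oc1cc(OC)c(OC)c(OC)c1Oc1cc(OC)c(c(OC)c1)Oc1cc(OC)c(OC)c(OC)c1Oc1cc(OC)c(OC)c(OC)c1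
A8 | alternative 3 | octamer with the ring A triol free and rings B to H as methyl ethers | Oc1cc(O)c(c(O)c1)Oc1cc(OC)c(c(OC)c1)Oc1cc(OC)c(OC)c(OC)c1Oc1cc(OC)c(c(OC)c1)Oc1cc(OC)c(OC)c(OC)c1Oc1cc(OC)c(c(OC)c1)Oc1cc(OC)c(OC)c(OC)c1Oc1cc(OC)c(OC)c(OC)c1
A9 | alternative 3 | B–H heptamer phenol (rings B to H as methyl ethers; hydroxyl free on C1 of ring B) | Oc1cc(OC)c(c(OC)c1)Oc1cc(OC)c(OC)c(OC)c1Oc1cc(OC)c(c(OC)c1)Oc1cc(OC)c(OC)c(OC)c1Oc1cc(OC)c(c(OC)c1)Oc1cc(OC)c(OC)c(OC)c1Oc1cc(OC)c(OC)c(OC)c1
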